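**Retrosynthetic overview**
1. Ring A is cut at C5–C6. Its C6 oxygen and C4 methyl, meta to each other, map onto the ketene carbon of an acetic acid arm on C7a and an isopropenyl group on C3a of a fully substituted furan (ring B). 6π-Electrocyclisation of that furylketene gives the benzofuran as its 6-acetate; acetate and ether cleavage finish the synthesis.
2. The isopropenyl group is made from a C3 carboxyl group (acid chloride, methyl ketone, methylenation), so no electrophilic halogenation is needed next to the electron-rich ring C. The acetic arm is held meanwhile as an allyl ester, singled out through a cyclic anhydride.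
3. Ring B is closed with all four substituents in place by annulation of a ring C nitroalkene with symmetrical di-tert-butyl 3-oxopentanedioate.
4. The nitroalkene comes from 3,5-dimethoxy-2,4-dimethylbenzaldehyde and methyl 4-nitrobutanoate; the aldehyde comes from 3,5-dimethoxy-4-methylbenzoic acid by bromination and Suzuki methylation.
5. Ring order: C (purchased), then B (step 6), then A (step 12).

Key step: step 12

Remark: monocyclic intermediates carry furan numbering and bicyclic ones benzofuran numbering (ring A = benzo ring, ring B = furan, ring C = pendant aryl ring); Ar = 3,5-dimethoxy-2,4-dimethylphenyl throughout.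

**Step 1**
Reactants: 1 3,5-dimethoxy-4-methylbenzoic acid
Product: 2 (3,5-dimethoxy-4-methylphenyl)methanol
Conditions: BH3·THF, THF, 0 → 23 °C; aqueous work-up
Reagents that add atoms: none
Why: Borane reduction of a carboxylic acid via the acyloxyborane should give the benzyl alcohol and leave the aryl ethers untouched.

**Step 2**
Reactants: 2 (3,5-dimethoxy-4-methylphenyl)methanol
Product: 3 3,5-dimethoxy-4-methylbenzaldehyde
Conditions: MnO2 (activated, excess), CH2Cl2, 23 °C
Reagents that add atoms: none
Why: Heterogeneous MnO2 oxidation of a benzylic alcohol should stop cleanly at the aldehyde.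

**Step 3**
Reactants: 3 3,5-dimethoxy-4-methylbenzaldehyde
Product: 4 2-bromo-3,5-dimethoxy-4-methylbenzaldehyde
Conditions: NBS (1.0 equiv), MeCN, 0 → 23 °C
Reagents that add atoms: N-bromosuccinimide, O=C1CCC(=O)N1Br
Why: Electrophilic aromatic bromination should go to C2 (equivalent to C6), the only free position ortho and para to the two methoxy groups, and one equivalent should stop at the monobromide.

**Step 4**
Reactants: 4 2-bromo-3,5-dimethoxy-4-methylbenzaldehyde
Product: 5 3,5-dimethoxy-2,4-dimethylbenzaldehyde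
Conditions: MeB(OH)2, Pd(OAc)2 (5 mol%), SPhos (10 mol%), K3PO4, toluene/H2O, 100 °C
Reagents that add atoms: methylboronic acid, CB(O)O
Why: Suzuki–Miyaura methylation; the ortho-formyl group speeds oxidative addition and the bulky biarylphosphine should cope with the di-ortho-substituted bromide.

**Step 5**
Reactants: 5 3,5-dimethoxy-2,4-dimethylbenzaldehyde; 6 methyl 4-nitrobutanoate
Product: 7 methyl (4E)-5-Ar-4-nitropent-4-enoate
Conditions: NH4OAc, AcOH, 100 °C
Reagents that add atoms: none
Why: Henry (nitroaldol) condensation with dehydration should give the conjugated nitroalkene as the thermodynamically preferred E isomer (aryl trans to nitro).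

**Step 6**
Reactants: 7 methyl (4E)-5-Ar-4-nitropent-4-enoate; 8 di-tert-butyl 3-oxopentanedioate
Product: 10 tert-butyl 2-(2-tert-butoxy-2-oxoethyl)-4-Ar-5-(3-methoxy-3-oxopropyl)furan-3-carboxylate, via Michael adduct 9 (not isolated)
Conditions: KF (2 equiv), DME, 23 °C, then 80 °C
Reagents that add atoms: none
Why: Nitroalkene furan annulation of the Feist–Benary/Yoshikoshi type: the C2 carbanion of 8 adds to the aryl-bearing carbon of 7, the ketone enol oxygen closes onto the aci-nitro carbon, and loss of water and nitroxyl aromatises ring B; because 8 is symmetrical, the aryl carbon can only become C4, the nitro carbon C5, the ester-bearing carbon C3 and the ketone carbon C2.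

**Step 7**
Reactants: 10 tert-butyl 2-(2-tert-butoxy-2-oxoethyl)-4-Ar-5-(3-methoxy-3-oxopropyl)furan-3-carboxylate
Product: 11 2-(carboxymethyl)-4-Ar-5-(3-methoxy-3-oxopropyl)furan-3-carboxylic acid
Conditions: TFA/CH2Cl2 (1:2), 0 → 23 °C
Reagents that add atoms: none
Why: Acidolysis with loss of isobutene should remove both tert-butyl esters, while the primary methyl ester and the acceptor-substituted furan are stable to TFA.

**Step 8**
Reactants: 11 2-(carboxymethyl)-4-Ar-5-(3-methoxy-3-oxopropyl)furan-3-carboxylic acid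
Product: 13 4-Ar-5-(3-methoxy-3-oxopropyl)-2-[2-oxo-2-(prop-2-en-1-yloxy)ethyl]furan-3-carboxylic acid, via cyclic anhydride 12 (not isolated)
Conditions: Ac2O, toluene, 80 °C; evaporate; allyl alcohol, 70 °C
Reagents that add atoms: allyl alcohol (prop-2-en-1-ol), C=CCO
Why: Dehydration gives the six-membered homophthalic-type anhydride, and regioselective anhydride alcoholysis should occur at the non-conjugated CH2–C=O carbonyl (the furan-3-carbonyl is a hindered vinylogous carbonate), so only the acetic arm becomes an allyl ester.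

**Step 9**
Reactants: 13 4-Ar-5-(3-methoxy-3-oxopropyl)-2-[2-oxo-2-(prop-2-en-1-yloxy)ethyl]furan-3-carboxylic acid
Product: 15 prop-2-en-1-yl 2-[3-acetyl-4-Ar-5-(3-methoxy-3-oxopropyl)furan-2-yl]acetate, via acid chloride 14 (not isolated)
Conditions: (COCl)2, DMF (cat.), CH2Cl2, 0 → 23 °C; evaporate; Me2CuLi, THF, −78 °C
Reagents that add atoms: lithium dimethylcuprate Me2CuLi, [Li+].C[Cu-]C; oxalyl chloride, O=C(Cl)C(=O)Cl (chlorine of 14 only)
Why: Acid chloride formation followed by Gilman cuprate acylation; at −78 °C the cuprate should react with the acid chloride far faster than with the methyl and allyl esters and should not add to the ketone formed.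

**Step 10**
Reactants: 15 prop-2-en-1-yl 2-[3-acetyl-4-Ar-5-(3-methoxy-3-oxopropyl)furan-2-yl]acetate
Product: 16 prop-2-en-1-yl 2-[4-Ar-5-(3-methoxy-3-oxopropyl)-3-(prop-1-en-2-yl)furan-2-yl]acetate
Conditions: Zn, CH2Br2, TiCl4 (premixed in THF), CH2Cl2, 0 → 23 °C; cold NaHCO3 quench
Reagents that add atoms: dibromomethane, BrCBr
Why: Takai–Lombardo methylenation uses a non-basic titanium methylene reagent that olefinates hindered, enolisable ketones and leaves esters alone, which avoids the Claisen closure between the acetyl group and the neighbouring ester that a basic ylide would invite.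

**Step 11**
Reactants: 16 prop-2-en-1-yl 2-[4-Ar-5-(3-methoxy-3-oxopropyl)-3-(prop-1-en-2-yl)furan-2-yl]acetate
Product: 17 2-[4-Ar-5-(3-methoxy-3-oxopropyl)-3-(prop-1-en-2-yl)furan-2-yl]acetic acid
Conditions: Pd(PPh3)4 (5 mol%), morpholine, THF, 23 °C; pH 4 work-up
Reagents that add atoms: none
Why: Tsuji–Trost deallylation through a π-allylpalladium complex trapped by morpholine should free the acid under neutral conditions; an acid-labile ester was avoided because protic acid would add the carboxyl group across the isopropenyl group as a lactone.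

**Step 12**
Reactants: 17 2-[4-Ar-5-(3-methoxy-3-oxopropyl)-3-(prop-1-en-2-yl)furan-2-yl]acetic acid
Product: 22 methyl 3-[6-acetoxy-3-Ar-4-methyl-1-benzofuran-2-yl]propanoate, via mixed anhydride 18 (not isolated), via furylketene 19 (not isolated), via dienone 20 (not isolated), via phenol 21 (not isolated)
Conditions: Ac2O, NaOAc, 140 °C
Reagents that add atoms: acetic anhydride, CC(=O)OC(C)=O
Why: Acetic anhydride turns the acetic acid arm into mixed anhydride 18, and acetate-promoted loss of acetic acid gives furylketene 19, in which the ketene C=C, the furan C7a=C3a bond and the isopropenyl C=C form a 1,3,5-hexatriene held cis by the ring. Thermal disrotatory 6π-electrocyclisation joins the ketene carbon (C6) to the isopropenyl CH2 (C5) and closes the six-membered ring A as dienone 20, which enolises to phenol 21 with return of furan aromaticity and is O-acetylated to 22. The closest known reaction type is the acetic anhydride–sodium acetate benzannulation of ortho-alkenyl arylacetic acids and Stobbe half-acids through aryl- or dienylketenes. No stereocentre is formed. The step needs activation of one carboxyl group only and a single mode of closure: the acetic arm is the only free acid (the propanoate is a methyl ester), and the ketene carbon can reach only the isopropenyl terminus, so oxygen must end at C6 and the methyl at C4. The reactive s-cis arrangement turns the isopropenyl methyl towards the twisted ring C, the same peri relationship that the target itself has.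

**Step 13**
Reactants: 22 methyl 3-[6-acetoxy-3-Ar-4-methyl-1-benzofuran-2-yl]propanoate
Product: 21 methyl 3-[3-Ar-6-hydroxy-4-methyl-1-benzofuran-2-yl]propanoate
Conditions: K2CO3 (cat.), MeOH, 23 °C
Reagents that add atoms: none
Why: Base-catalysed transesterification should remove the aryl acetate, while the methyl ester is unchanged in methanol.

**Step 14**
Reactants: 21 methyl 3-[3-Ar-6-hydroxy-4-methyl-1-benzofuran-2-yl]propanoate
Product: 23 Talarominine A, methyl 3-[3-(3,5-dihydroxy-2,4-dimethylphenyl)-6-hydroxy-4-methyl-1-benzofuran-2-yl]propanoate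
Conditions: BBr3, CH2Cl2, −78 → 0 °C; then MeOH, 0 → 23 °C
Reagents that add atoms: none
Why: BBr3 ether cleavage (O–B complexation, bromide attack on methyl) should remove both ring C methyl ethers; low temperature spares the ester, and the methanolic HBr formed on quenching would re-esterify any acid that did form.

**Compound list**
1 | 3,5-dimethoxy-4-methylbenzoic acid | COc1cc(C(=O)O)cc(OC)c1C | starting material
2 | (3,5-dimethoxy-4-methylphenyl)methanol | OCc1cc(OC)c(C)c(OC)c1 | intermediate
3 | 3,5-dimethoxy-4-methylbenzaldehyde | O=Cc1cc(OC)c(C)c(OC)c1 | intermediate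
4 | 2-bromo-3,5-dimethoxy-4-methylbenzaldehyde | O=Cc1cc(OC)c(C)c(OC)c1Br | intermediate
5 | 3,5-dimethoxy-2,4-dimethylbenzaldehyde | O=Cc1cc(OC)c(C)c(OC)c1C | intermediate
6 | methyl 4-nitrobutanoate | COC(=O)CCC[N+](=O)[O-] | starting material
7 | methyl (4E)-5-(3,5-dimethoxy-2,4-dimethylphenyl)-4-nitropent-4-enoate | COC(=O)CC/C(=C\c1cc(OC)c(C)c(OC)c1C)[N+](=O)[O-] | intermediate
8 | di-tert-butyl 3-oxopentanedioate | CC(C)(C)OC(=O)CC(=O)CC(=O)OC(C)(C)C | starting material
9 | di-tert-butyl 2-[1-(3,5-dimethoxy-2,4-dimethylphenyl)-5-methoxy-2-nitro-5-oxopentyl]-3-oxopentanedioate (mixture of diastereomers) | COC(=O)CCC([N+](=O)[O-])C(c1cc(OC)c(C)c(OC)c1C)C(C(=O)OC(C)(C)C)C(=O)CC(=O)OC(C)(C)C | intermediate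
10 | tert-butyl 2-(2-tert-butoxy-2-oxoethyl)-4-(3,5-dimethoxy-2,4-dimethylphenyl)-5-(3-methoxy-3-oxopropyl)furan-3-carboxylate | COC(=O)CCc1oc(CC(=O)OC(C)(C)C)c(C(=O)OC(C)(C)C)c1-c1cc(OC)c(C)c(OC)c1C | intermediate
11 | 2-(carboxymethyl)-4-(3,5-dimethoxy-2,4-dimethylphenyl)-5-(3-methoxy-3-oxopropyl)furan-3-carboxylic acid | COC(=O)CCc1oc(CC(=O)O)c(C(=O)O)c1-c1cc(OC)c(C)c(OC)c1C | intermediate
12 | methyl 3-[3-(3,5-dimethoxy-2,4-dimethylphenyl)-4,6-dioxo-6,7-dihydro-4H-furo[3,2-c]pyran-2-yl]propanoate | COC(=O)CCc1oc2c(c1-c1cc(OC)c(C)c(OC)c1C)C(=O)OC(=O)C2 | intermediate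
13 | 4-(3,5-dimethoxy-2,4-dimethylphenyl)-5-(3-methoxy-3-oxopropyl)-2-[2-oxo-2-(prop-2-en-1-yloxy)ethyl]furan-3-carboxylic acid | COC(=O)CCc1oc(CC(=O)OCC=C)c(C(=O)O)c1-c1cc(OC)c(C)c(OC)c1C | intermediate
14 | prop-2-en-1-yl 2-[3-(chlorocarbonyl)-4-(3,5-dimethoxy-2,4-dimethylphenyl)-5-(3-methoxy-3-oxopropyl)furan-2-yl]acetate | COC(=O)CCc1oc(CC(=O)OCC=C)c(C(=O)Cl)c1-c1cc(OC)c(C)c(OC)c1C | intermediate
15 | prop-2-en-1-yl 2-[3-acetyl-4-(3,5-dimethoxy-2,4-dimethylphenyl)-5-(3-methoxy-3-oxopropyl)furan-2-yl]acetate | COC(=O)CCc1oc(CC(=O)OCC=C)c(C(C)=O)c1-c1cc(OC)c(C)c(OC)c1C | intermediate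
16 | prop-2-en-1-yl 2-[4-(3,5-dimethoxy-2,4-dimethylphenyl)-5-(3-methoxy-3-oxopropyl)-3-(prop-1-en-2-yl)furan-2-yl]acetate | COC(=O)CCc1oc(CC(=O)OCC=C)c(C(C)=C)c1-c1cc(OC)c(C)c(OC)c1C | intermediate
17 | 2-[4-(3,5-dimethoxy-2,4-dimethylphenyl)-5-(3-methoxy-3-oxopropyl)-3-(prop-1-en-2-yl)furan-2-yl]acetic acid | COC(=O)CCc1oc(CC(=O)O)c(C(C)=C)c1-c1cc(OC)c(C)c(OC)c1C | intermediate
18 | acetic 2-[4-(3,5-dimethoxy-2,4-dimethylphenyl)-5-(3-methoxy-3-oxopropyl)-3-(prop-1-en-2-yl)furan-2-yl]acetic anhydride | COC(=O)CCc1oc(CC(=O)OC(C)=O)c(C(C)=C)c1-c1cc(OC)c(C)c(OC)c1C | intermediate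
19 | methyl 3-[3-(3,5-dimethoxy-2,4-dimethylphenyl)-5-(2-oxoethenyl)-4-(prop-1-en-2-yl)furan-2-yl]propanoate | COC(=O)CCc1oc(C=C=O)c(C(C)=C)c1-c1cc(OC)c(C)c(OC)c1C | intermediate
20 | methyl 3-[3-(3,5-dimethoxy-2,4-dimethylphenyl)-4-methyl-6-oxo-5,6-dihydro-1-benzofuran-2-yl]propanoate | COC(=O)CCC1=C(c2cc(OC)c(C)c(OC)c2C)C2=C(C)CC(=O)C=C2O1 | intermediate
21 | methyl 3-[3-(3,5-dimethoxy-2,4-dimethylphenyl)-6-hydroxy-4-methyl-1-benzofuran-2-yl]propanoate | COC(=O)CCc1oc2cc(O)cc(C)c2c1-c1cc(OC)c(C)c(OC)c1C | intermediate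
22 | methyl 3-[6-acetoxy-3-(3,5-dimethoxy-2,4-dimethylphenyl)-4-methyl-1-benzofuran-2-yl]propanoate | COC(=O)CCc1oc2cc(OC(C)=O)cc(C)c2c1-c1cc(OC)c(C)c(OC)c1C | intermediate
23 | Talarominine A, methyl 3-[3-(3,5-dihydroxy-2,4-dimethylphenyl)-6-hydroxy-4-methyl-1-benzofuran-2-yl]propanoate | COC(=O)CCc1oc2cc(O)cc(C)c2c1-c1cc(O)c(C)c(O)c1C | target

**Step count**
Total: 14 steps. Longest linear sequence: 14 steps (1 → 23).

**Steps most likely to fail**

1. Step 12. The ketene may be diverted before it cyclises: C-acetylation of the mixed anhydride with decarboxylation (Dakin–West-type), ketene dimerisation, or slow closure because the isopropenyl group, wedged between the ketene arm and ring C, rarely reaches the planar s-cis arrangement. The fallback sets out from 17 and comes back at 21; it closes ring A by olefin metathesis at C4=C5 instead. Compound 17 would be converted under neutral conditions with 1-chloro-N,N,2-trimethylprop-1-en-1-amine into 2-[4-Ar-5-(3-methoxy-3-oxopropyl)-3-(prop-1-en-2-yl)furan-2-yl]acetyl chloride F1. Stille acylation with tributyl(vinyl)stannane and Pd(PPh3)4 would give the vinyl ketone methyl 3-[3-Ar-5-(2-oxobut-3-en-1-yl)-4-(prop-1-en-2-yl)furan-2-yl]propanoate F2. Ring-closing metathesis with the second-generation Grubbs catalyst would join the isopropenyl and enone alkenes to methyl 3-[3-Ar-4-methyl-6-oxo-6,7-dihydro-1-benzofuran-2-yl]propanoate F3, which should tautomerise in the flask to phenol 21; step 14 then follows.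

2. Step 6. The Michael adduct may stall at the nitronate without closing, may lose isobutene on heating, or may react a second time through the other active methylene of 8. The fallback sets out from 7 (with 8) and comes back at 10; it separates C–C bond formation from ring closure. Michael addition alone (Et3N cat., THF, 23 °C) would give 9, which is isolated this time. A McMurry–Nef reaction (TiCl3, NH4OAc buffer, aqueous THF) would turn the secondary nitro group into a ketone, giving the 1,4-diketone di-tert-butyl 2-[1-Ar-5-methoxy-2,5-dioxopentyl]-3-oxopentanedioate F4. Paal–Knorr cyclodehydration (PPTS, toluene, 70 °C) would then give 10.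

3. Step 10. Methylenation of the acetyl group, flanked by ring C and the acetate arm, may be incomplete, or the Lewis-acidic medium may enolise or degrade the keto ester. The fallback sets out from 15 and comes back at 16; it replaces carbonyl olefination by addition and elimination. MeMgBr/CeCl3 (THF, −78 °C, quenched cold so that the alkoxide does not lactonise onto the allyl ester) would give the tertiary alcohol prop-2-en-1-yl 2-[4-Ar-3-(2-hydroxypropan-2-yl)-5-(3-methoxy-3-oxopropyl)furan-2-yl]acetate F5. Dehydration with Burgess reagent (toluene, 50 °C) would give 16.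

**Further compounds**
F1 | step 12 | 2-[4-(3,5-dimethoxy-2,4-dimethylphenyl)-5-(3-methoxy-3-oxopropyl)-3-(prop-1-en-2-yl)furan-2-yl]acetyl chloride | COC(=O)CCc1oc(CC(=O)Cl)c(C(C)=C)c1-c1cc(OC)c(C)c(OC)c1C
F2 | step 12 | methyl 3-[3-(3,5-dimethoxy-2,4-dimethylphenyl)-5-(2-oxobut-3-en-1-yl)-4-(prop-1-en-2-yl)furan-2-yl]propanoate | COC(=O)CCc1oc(CC(=O)C=C)c(C(C)=C)c1-c1cc(OC)c(C)c(OC)c1C
F3 | step 12 | methyl 3-[3-(3,5-dimethoxy-2,4-dimethylphenyl)-4-methyl-6-oxo-6,7-dihydro-1-benzofuran-2-yl]propanoate | COC(=O)CCc1oc2c(c1-c1cc(OC)c(C)c(OC)c1C)C(C)=CC(=O)C2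
F4 | step 6 | di-tert-butyl 2-[1-(3,5-dimethoxy-2,4-dimethylphenyl)-5-methoxy-2,5-dioxopentyl]-3-oxopentanedioate | COC(=O)CCC(=O)C(c1cc(OC)c(C)c(OC)c1C)C(C(=O)OC(C)(C)C)C(=O)CC(=O)OC(C)(C)C
F5 | step 10 | prop-2-en-1-yl 2-[4-(3,5-dimethoxy-2,4-dimethylphenyl)-3-(2-hydroxypropan-2-yl)-5-(3-methoxy-3-oxopropyl)furan-2-yl]acetate | COC(=O)CCc1oc(CC(=O)OCC=C)c(C(C)(C)O)c1-c1cc(OC)c(C)c(OC)c1C
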